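Per micromolar of enzyme, the noon and spring runs make about the same target for each unit of starting material lost, and this ratio is carried here to the flask, which holds less enzyme.

| setting | noon | spring | flask |
|---|---|---|---|
| starting material | 0.0050 M | 0.0050 M | 0.0050 M |
| second substrate | 5 mM | 5 mM | 5.00 mM |
| enzyme | 0.27 µM | 0.42 µM | 0.19 µM |
| remark | run made earlier | run made earlier |  |

| noon: time / min | noon: target / % | spring: time / min | spring: target / % |
|---|---|---|---|
| 0.167 | 63.1 | 0.250 | 91.0 |
| 0.500 | 88.3 | 0.333 | 90.5 |
| 0.833 | 86.2 | 0.500 | 90.9 |
| 1.33 | 86.4 | 0.833 | 90.8 |
| 2.00 | 87.3 | 1.33 | 91.2 |
| 2.50 | 85.3 | 2.00 | 89.4 |
| 3.00 | 86.6 | 3.00 | 90.6 |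

(each reading ± 1 percentage point)

- apparent order in enzyme when 50% of the starting material are converted (percent change of the rate of making target for one percent more enzyme charged)
- apparent order in second substrate when 50% of the starting material are converted (percent change of the rate of making target for one percent more second substrate charged)
- factor on the rate of making target when 50% of the starting material are converted if second substrate is charged twice over

- no earlier run changes the charge of second substrate; that part of a forecast is a guess

The noon run levels at 86.7% target and the spring run at 90.6%, so the remainder is read as starting material lost by a path that runs without enzyme. Target over loss is then 6.51 and 9.67, and division by the enzyme charged gives 24.1 /µM and 23.0 /µM. Their mean, 23.6 /µM, is the selectivity factor per enzyme, target made per loss for each micromolar of enzyme charged. The same two ratios read as an order in enzyme of 0.896, which is taken as about one. No earlier run varies second substrate, so its order stays a guess.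

For the flask, 0.19 µM enzyme is reckoned to give a ratio of 4.48, so its curve is expected to run into a level of 81.7% target. The first noon reading, scaled in proportion to enzyme, gives a mean slope over the opening stretch of 2.66 /min as a fraction of the charge. Drawn straight, that slope meets the expected level at 0.307 min, which is taken as an estimate of the knee, and beyond it the flask's curve is expected to lie flat, as both earlier runs do out to 3.00 min.

The forecast, reading the plateaus as “a parallel enzyme-independent loss of starting material”, gave 0.97 for the order in enzyme, 0.15 for the order in second substrate and 1.1 for the doubling factor.

The flask gives 1.0 in enzyme, −0.084 in second substrate and a doubling factor of 0.922, so a doubled charge of second substrate lowers the rate of making target when 50% of the starting material are converted.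

    starting material + enzyme ⇌ complex A (K = 3000 /M, k = 4.20 × 10⁶ /M/s)
    complex A → enzyme + target (k = 1600 /s)
    second substrate + enzyme ⇌ complex B (K = 140 /M, k = 2.70 × 10⁷ /M/s)
    complex B → enzyme + second product (k = 15000 /s)
    starting material → uncatalysed product (k = 0.0200 /s)

At 0.181 min in the flask, the step from starting material and enzyme to complex A, taken as its forward rate alone, stands to the step to uncatalysed product at a ratio of 10. By 3.00 min the flask holds 81.9% target against 18.1% uncatalysed product, which makes 23.8 /µM as its selectivity factor per enzyme, where the noon and spring readings gave 23.6 /µM.

The runs come from a simulation from invented constants, noise included.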